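**Retrosynthetic overview**
1. Target 26 ⇐ silyl ether 25 ⇐ acyclic bromo‑chloro dialdehyde 23 in one CrCl2/NiCl2 operation. The 2‑bromoallyl chloride unit first closes the seven‑membered ring (C3a–C4), then its vinyl bromide closes the five‑membered ring (C2–C3).
2. 23 ⇐ enone from δ‑lactone 9 (fragment 1: C4–C7 and side chain) plus the alkenylmagnesium from iodide 17 (fragment 2: C1–C3, C3a, C8, C8a); then acetate, CBS reduction (C7), TBS ether, acetal hydrolysis.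
3. 9 ⇐ organocatalytic Michael addition (propanal + alkylidene malonate 3), Brown allylation, Krapcho lactonisation, cross‑metathesis.
4. 17 ⇐ asymmetric Cr‑mediated 2‑haloallylation of 2‑bromoacrolein 15 with iodoallyl bromide 14 (from alkyne 10), then chlorination.
5. Ring order: seven‑membered ring first, five‑membered ring second, both in step 16.

Assumption: 4,4‑diethoxybut‑1‑yne (10) and 2‑bromoprop‑2‑enal (15) are taken as catalogue reagents.
Locants C1–C8a are those of the azulene ring in the name of 26; C1′–C7′ are those of its heptenyl side chain.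

**Step 1**
Reactants: 1 2,2‑dimethoxyacetaldehyde; 2 dimethyl propanedioate
Product: 3 dimethyl 2‑(2,2‑dimethoxyethylidene)propanedioate
Conditions: piperidine (cat.), AcOH (cat.), toluene, reflux, Dean–Stark
Reagents that add atoms: none
Why: Knoevenagel condensation of a non‑enolisable aldehyde with the malonate CH‑acid, driven by azeotropic removal of water; no stereocentre is formed.

**Step 2**
Reactants: 3 dimethyl 2‑(2,2‑dimethoxyethylidene)propanedioate; 4 propanal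
Product: 5 dimethyl 2‑[(2S,3S)‑1,1‑dimethoxy‑3‑methyl‑4‑oxobutan‑2‑yl]propanedioate
Conditions: (R)‑α,α‑diphenylprolinol TMS ether (10 mol %), PhCO2H (10 mol %), EtOH, 0 °C
Reagents that add atoms: none
Why: Enamine‑catalysed Michael addition (Hayashi–Jørgensen type) in which the (E)‑enamine of propanal adds through the acyclic synclinal transition state on the face remote from the CPh2OTMS group, setting the future C5 and C2′ as the syn pair.

**Step 3**
Reactants: 5 dimethyl 2‑[(2S,3S)‑1,1‑dimethoxy‑3‑methyl‑4‑oxobutan‑2‑yl]propanedioate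
Product: 6 dimethyl 2‑[(2S,3S,4S)‑4‑hydroxy‑1,1‑dimethoxy‑3‑methylhept‑6‑en‑2‑yl]propanedioate
Conditions: (−)‑Ipc2B(allyl), Et2O, −78 °C; then ethanolamine
Reagents that add atoms: (−)‑B‑allyldiisopinocampheylborane, C=CCB([C@@H]1C[C@@H]2C[C@H]([C@H]1C)C2(C)C)[C@@H]1C[C@@H]2C[C@H]([C@H]1C)C2(C)C
Why: Brown allylboration through a Zimmerman–Traxler chair, in which the reagent attacks the Si face that is also the Felkin–Anh face of the α‑methyl aldehyde, giving the (S)‑carbinol C3′ syn to the C2′ methyl.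

**Step 4**
Reactants: 6 dimethyl 2‑[(2S,3S,4S)‑4‑hydroxy‑1,1‑dimethoxy‑3‑methylhept‑6‑en‑2‑yl]propanedioate
Product: 8 (4R,5S,6S)‑4‑(dimethoxymethyl)‑5‑methyl‑6‑(prop‑2‑en‑1‑yl)oxan‑2‑one, via lactone methyl ester 7 (not isolated)
Conditions: LiCl, DMSO/H2O, 140 °C
Reagents that add atoms: none
Why: Thermal δ‑lactonisation onto one malonate ester followed by Krapcho dealkoxycarbonylation of the other (chloride attack at O‑methyl, then loss of CO2); no stereocentre is touched.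

**Step 5**
Reactants: 8 (4R,5S,6S)‑4‑(dimethoxymethyl)‑5‑methyl‑6‑(prop‑2‑en‑1‑yl)oxan‑2‑one
Product: 9 (4R,5S,6S)‑4‑(dimethoxymethyl)‑5‑methyl‑6‑(3‑methylbut‑2‑en‑1‑yl)oxan‑2‑one
Conditions: 2‑methylbut‑2‑ene (excess), second‑generation Grubbs catalyst RuCl2(=CHPh)(PCy3)(H2IMes) (3 mol %), CH2Cl2, 40 °C
Reagents that add atoms: 2‑methylbut‑2‑ene, CC=C(C)C
Why: Olefin cross‑metathesis of the terminal alkene with excess 2‑methylbut‑2‑ene installs the prenyl terminus; lactone and acetal are inert and no stereocentre is involved.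

**Step 6**
Reactants: 10 4,4‑diethoxybut‑1‑yne
Product: 11 5,5‑diethoxypent‑2‑yn‑1‑ol
Conditions: n‑BuLi, THF, −78 °C; (CH2O)n, −78 °C → rt
Reagents that add atoms: formaldehyde (as paraformaldehyde), C=O
Why: Hydroxymethylation of the lithium acetylide (1,2‑addition to formaldehyde) gives the propargylic alcohol.

**Step 7**
Reactants: 11 5,5‑diethoxypent‑2‑yn‑1‑ol
Product: 13 (E)‑5,5‑diethoxy‑2‑iodopent‑2‑en‑1‑ol, via vinylstannane 12 (not isolated)
Conditions: Bu3SnH, PdCl2(PPh3)2 (2 mol %), THF, 0 °C; then I2, CH2Cl2, 0 °C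
Reagents that add atoms: iodine, II
Why: Pd‑catalysed syn‑hydrostannylation places tin on the carbon next to CH2OH (hydroxyl‑directed proximal regiochemistry) and iododestannylation with retention fixes the 2‑iodoallyl unit.

**Step 8**
Reactants: 13 (E)‑5,5‑diethoxy‑2‑iodopent‑2‑en‑1‑ol
Product: 14 (E)‑1‑bromo‑5,5‑diethoxy‑2‑iodopent‑2‑ene
Conditions: CBr4, PPh3, CH2Cl2, 0 °C
Reagents that add atoms: tetrabromomethane, BrC(Br)(Br)Br
Why: Appel bromination of the primary allylic alcohol by SN2 on the alkoxyphosphonium ion without allylic shift; acetal and vinyl iodide are inert.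

**Step 9**
Reactants: 14 (E)‑1‑bromo‑5,5‑diethoxy‑2‑iodopent‑2‑ene; 15 2‑bromoprop‑2‑enal
Product: 16 (3R,4S)‑2‑bromo‑4‑(2,2‑diethoxyethyl)‑5‑iodohexa‑1,5‑dien‑3‑ol
Conditions: CrCl2 (3 equiv), Et3N, chiral oxazoline–sulfonamide ligand (Kishi type, enantiomer that gives the 3R carbinol), cobalt phthalocyanine CoC32H16N8 (cat.), THF, 0 °C
Reagents that add atoms: none
Why: Kishi‑type asymmetric 2‑haloallylation (Nozaki–Hiyama allylation) in which only the allylic bromide is activated in the absence of nickel and the ligand‑bound allylchromium species adds through a chair transition state with the γ‑substituent equatorial, giving the anti adduct on one aldehyde face and thereby fixing the future C8a (the carbinol centre is erased later).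

**Step 10**
Reactants: 16 (3R,4S)‑2‑bromo‑4‑(2,2‑diethoxyethyl)‑5‑iodohexa‑1,5‑dien‑3‑ol
Product: 17 (3S,4S)‑2‑bromo‑3‑chloro‑4‑(2,2‑diethoxyethyl)‑5‑iodohexa‑1,5‑diene
Conditions: PPh3, Cl3CC(O)CCl3, CH2Cl2, 0 °C
Reagents that add atoms: hexachloroacetone, ClC(Cl)(Cl)C(=O)C(Cl)(Cl)Cl
Why: Appel‑type chlorination under Magid conditions converts the allylic alcohol into the chloride by SN2 with inversion and without allylic shift under neutral conditions that spare the acetal.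

**Step 11**
Reactants: 17 (3S,4S)‑2‑bromo‑3‑chloro‑4‑(2,2‑diethoxyethyl)‑5‑iodohexa‑1,5‑diene; 9 (4R,5S,6S)‑4‑(dimethoxymethyl)‑5‑methyl‑6‑(3‑methylbut‑2‑en‑1‑yl)oxan‑2‑one
Product: 19 (3S,4R,8R,9S,10S)‑2‑bromo‑3‑chloro‑4‑(2,2‑diethoxyethyl)‑8‑(dimethoxymethyl)‑10‑hydroxy‑9,13‑dimethyl‑5‑methylidenetetradeca‑1,12‑dien‑6‑one, via alkenylmagnesium chloride 18 (not isolated)
Conditions: i‑PrMgCl·LiCl, THF, −40 °C; then 9, −40 → −10 °C; aq. NH4Cl
Reagents that add atoms: none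
Why: Knochel iodine–magnesium exchange is selective for the alkenyl iodide over the alkenyl bromide and the allylic chloride, and acyl substitution on the δ‑lactone stops at the ketone because the magnesium hemiketal alkoxide persists until quench; no stereocentre changes.

**Step 12**
Reactants: 19 (3S,4R,8R,9S,10S)‑2‑bromo‑3‑chloro‑4‑(2,2‑diethoxyethyl)‑8‑(dimethoxymethyl)‑10‑hydroxy‑9,13‑dimethyl‑5‑methylidenetetradeca‑1,12‑dien‑6‑one
Product: 20 (5S,6S,7R,11R,12S)‑13‑bromo‑12‑chloro‑11‑(2,2‑diethoxyethyl)‑7‑(dimethoxymethyl)‑2,6‑dimethyl‑10‑methylidene‑9‑oxotetradeca‑2,13‑dien‑5‑yl acetate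
Conditions: Ac2O, DMAP, pyridine, CH2Cl2, 0 °C → rt
Reagents that add atoms: acetic anhydride, CC(=O)OC(C)=O
Why: DMAP‑catalysed acetylation of the only free hydroxyl installs the side‑chain acetate now, so no selective acylation is needed at the end.

**Step 13**
Reactants: 20 (5S,6S,7R,11R,12S)‑13‑bromo‑12‑chloro‑11‑(2,2‑diethoxyethyl)‑7‑(dimethoxymethyl)‑2,6‑dimethyl‑10‑methylidene‑9‑oxotetradeca‑2,13‑dien‑5‑yl acetate
Product: 21 (5S,6S,7R,9S,11R,12S)‑13‑bromo‑12‑chloro‑11‑(2,2‑diethoxyethyl)‑7‑(dimethoxymethyl)‑9‑hydroxy‑2,6‑dimethyl‑10‑methylidenetetradeca‑2,13‑dien‑5‑yl acetate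
Conditions: (R)‑Me‑CBS oxazaborolidine (20 mol %), catecholborane, toluene, −78 °C
Reagents that add atoms: none
Why: Corey–Bakshi–Shibata reduction in which the 1‑alkenyl side of the enone acts as the large group, so the (R)‑catalyst delivers hydride to give the (S)‑allylic alcohol (future C7) under reagent control.

**Step 14**
Reactants: 21 (5S,6S,7R,9S,11R,12S)‑13‑bromo‑12‑chloro‑11‑(2,2‑diethoxyethyl)‑7‑(dimethoxymethyl)‑9‑hydroxy‑2,6‑dimethyl‑10‑methylidenetetradeca‑2,13‑dien‑5‑yl acetate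
Product: 22 (5S,6S,7R,9S,11R,12S)‑13‑bromo‑9‑{[tert‑butyl(dimethyl)silyl]oxy}‑12‑chloro‑11‑(2,2‑diethoxyethyl)‑7‑(dimethoxymethyl)‑2,6‑dimethyl‑10‑methylidenetetradeca‑2,13‑dien‑5‑yl acetate
Conditions: TBSOTf, 2,6‑lutidine, CH2Cl2, −78 °C
Reagents that add atoms: tert‑butyldimethylsilyl trifluoromethanesulfonate, CC(C)(C)[Si](C)(C)OS(=O)(=O)C(F)(F)F
Why: Low‑temperature silylation protects the future C7 hydroxyl (which would otherwise form a lactol with the C4 aldehyde) faster than the acetals are activated.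

**Step 15**
Reactants: 22 (5S,6S,7R,9S,11R,12S)‑13‑bromo‑9‑{[tert‑butyl(dimethyl)silyl]oxy}‑12‑chloro‑11‑(2,2‑diethoxyethyl)‑7‑(dimethoxymethyl)‑2,6‑dimethyl‑10‑methylidenetetradeca‑2,13‑dien‑5‑yl acetate
Product: 23 (5S,6S,7R,9S,11R,12S)‑13‑bromo‑9‑{[tert‑butyl(dimethyl)silyl]oxy}‑12‑chloro‑7‑formyl‑2,6‑dimethyl‑10‑methylidene‑11‑(2‑oxoethyl)tetradeca‑2,13‑dien‑5‑yl acetate
Conditions: PPTS (cat.), acetone/H2O 4:1, 50 °C
Reagents that add atoms: water, O
Why: Mild acid‑catalysed acetal hydrolysis unmasks both aldehydes while the secondary TBS ether, the acetate and the deactivated 2‑bromoallylic chloride survive and the α‑stereocentre of the new aldehyde is not enolised.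

**Step 16**
Reactants: 23 (5S,6S,7R,9S,11R,12S)‑13‑bromo‑9‑{[tert‑butyl(dimethyl)silyl]oxy}‑12‑chloro‑7‑formyl‑2,6‑dimethyl‑10‑methylidene‑11‑(2‑oxoethyl)tetradeca‑2,13‑dien‑5‑yl acetate
Product: 25 (2S,3S)‑2‑[(2R,3aR,4S,5R,7S,8aS)‑7‑{[tert‑butyl(dimethyl)silyl]oxy}‑2,4‑dihydroxy‑3,8‑dimethylidenedecahydroazulen‑5‑yl]‑6‑methylhept‑5‑en‑3‑yl acetate, via bromovinyl cycloheptanol 24 (not isolated)
Conditions: CrCl2 (10 equiv), NiCl2 (1 mol %), LiI (10 mol %), DMF/THF 1:1 (2 mM), 25 → 45 °C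
Reagents that add atoms: none
Why: Nozaki–Hiyama–Kishi allylation/alkenylation cascade in which the 2‑bromoallylchromium species from the allylic chloride adds through its γ‑carbon to the C4 aldehyde (only the seven‑membered closure is geometrically possible; the Zimmerman–Traxler chair gives the anti C3a/C4 pair, the C8a side arm stays anti to the forming bond to avoid A(1,3) strain with the bromovinyl group and so gives the trans ring junction, and Felkin–Anh attack anti to the C5 side chain puts the C4 hydroxyl cis to it), after which nickel‑catalysed activation of the vinyl bromide and addition to the remaining aldehyde closes the five‑membered ring with the C2 hydroxyl trans to the bulky C3a–C4 bond.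

**Step 17**
Reactants: 25 (2S,3S)‑2‑[(2R,3aR,4S,5R,7S,8aS)‑7‑{[tert‑butyl(dimethyl)silyl]oxy}‑2,4‑dihydroxy‑3,8‑dimethylidenedecahydroazulen‑5‑yl]‑6‑methylhept‑5‑en‑3‑yl acetate
Product: 26 (2S,3S)‑2‑[(2R,3aR,4S,5R,7S,8aS)‑2,4,7‑trihydroxy‑3,8‑dimethylidenedecahydroazulen‑5‑yl]‑6‑methylhept‑5‑en‑3‑yl acetate
Conditions: HF·pyridine, pyridine, THF, 0 °C → rt
Reagents that add atoms: none
Why: Fluoride‑mediated desilylation under buffered, non‑basic conditions leaves the acetate and the allylic alcohols intact and avoids acyl migration.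

**Compound list**
1 | 2,2‑dimethoxyacetaldehyde | COC(OC)C=O | starting material
2 | dimethyl propanedioate | COC(=O)CC(=O)OC | starting material
3 | dimethyl 2‑(2,2‑dimethoxyethylidene)propanedioate | COC(OC)C=C(C(=O)OC)C(=O)OC | intermediate
4 | propanal | CCC=O | starting material
5 | dimethyl 2‑[(2S,3S)‑1,1‑dimethoxy‑3‑methyl‑4‑oxobutan‑2‑yl]propanedioate | O=C[C@@H](C)[C@H](C(OC)OC)C(C(=O)OC)C(=O)OC | intermediate
6 | dimethyl 2‑[(2S,3S,4S)‑4‑hydroxy‑1,1‑dimethoxy‑3‑methylhept‑6‑en‑2‑yl]propanedioate | C=CC[C@H](O)[C@@H](C)[C@H](C(OC)OC)C(C(=O)OC)C(=O)OC | intermediate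
7 | methyl (4S,5S,6S)‑4‑(dimethoxymethyl)‑5‑methyl‑2‑oxo‑6‑(prop‑2‑en‑1‑yl)oxane‑3‑carboxylate (C3 epimers) | C=CC[C@@H]1OC(=O)C(C(=O)OC)[C@@H](C(OC)OC)[C@@H]1C | intermediate
8 | (4R,5S,6S)‑4‑(dimethoxymethyl)‑5‑methyl‑6‑(prop‑2‑en‑1‑yl)oxan‑2‑one | C=CC[C@@H]1OC(=O)C[C@@H](C(OC)OC)[C@@H]1C | intermediate
9 | (4R,5S,6S)‑4‑(dimethoxymethyl)‑5‑methyl‑6‑(3‑methylbut‑2‑en‑1‑yl)oxan‑2‑one | CC(C)=CC[C@@H]1OC(=O)C[C@@H](C(OC)OC)[C@@H]1C | intermediate
10 | 4,4‑diethoxybut‑1‑yne | C#CCC(OCC)OCC | starting material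
11 | 5,5‑diethoxypent‑2‑yn‑1‑ol | OCC#CCC(OCC)OCC | intermediate
12 | (E)‑5,5‑diethoxy‑2‑(tributylstannyl)pent‑2‑en‑1‑ol | OC/C(=C\CC(OCC)OCC)[Sn](CCCC)(CCCC)CCCC | intermediate
13 | (E)‑5,5‑diethoxy‑2‑iodopent‑2‑en‑1‑ol | OC/C(I)=C\CC(OCC)OCC | intermediate
14 | (E)‑1‑bromo‑5,5‑diethoxy‑2‑iodopent‑2‑ene | BrC/C(I)=C\CC(OCC)OCC | intermediate
15 | 2‑bromoprop‑2‑enal | C=C(Br)C=O | starting material
16 | (3R,4S)‑2‑bromo‑4‑(2,2‑diethoxyethyl)‑5‑iodohexa‑1,5‑dien‑3‑ol | C=C(Br)[C@H](O)[C@H](CC(OCC)OCC)C(I)=C | intermediate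
17 | (3S,4S)‑2‑bromo‑3‑chloro‑4‑(2,2‑diethoxyethyl)‑5‑iodohexa‑1,5‑diene | C=C(Br)[C@@H](Cl)[C@H](CC(OCC)OCC)C(I)=C | intermediate
18 | [(3R,4S)‑5‑bromo‑4‑chloro‑3‑(2,2‑diethoxyethyl)hexa‑1,5‑dien‑2‑yl]magnesium chloride | Cl[Mg]C(=C)[C@@H](CC(OCC)OCC)[C@H](Cl)C(Br)=C | intermediate
19 | (3S,4R,8R,9S,10S)‑2‑bromo‑3‑chloro‑4‑(2,2‑diethoxyethyl)‑8‑(dimethoxymethyl)‑10‑hydroxy‑9,13‑dimethyl‑5‑methylidenetetradeca‑1,12‑dien‑6‑one | CC(C)=CC[C@H](O)[C@@H](C)[C@H](C(OC)OC)CC(=O)C(=C)[C@@H](CC(OCC)OCC)[C@H](Cl)C(Br)=C | intermediate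
20 | (5S,6S,7R,11R,12S)‑13‑bromo‑12‑chloro‑11‑(2,2‑diethoxyethyl)‑7‑(dimethoxymethyl)‑2,6‑dimethyl‑10‑methylidene‑9‑oxotetradeca‑2,13‑dien‑5‑yl acetate | CC(C)=CC[C@H](OC(C)=O)[C@@H](C)[C@H](C(OC)OC)CC(=O)C(=C)[C@@H](CC(OCC)OCC)[C@H](Cl)C(Br)=C | intermediate
21 | (5S,6S,7R,9S,11R,12S)‑13‑bromo‑12‑chloro‑11‑(2,2‑diethoxyethyl)‑7‑(dimethoxymethyl)‑9‑hydroxy‑2,6‑dimethyl‑10‑methylidenetetradeca‑2,13‑dien‑5‑yl acetate | CC(C)=CC[C@H](OC(C)=O)[C@@H](C)[C@H](C(OC)OC)C[C@H](O)C(=C)[C@@H](CC(OCC)OCC)[C@H](Cl)C(Br)=C | intermediate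
22 | (5S,6S,7R,9S,11R,12S)‑13‑bromo‑9‑{[tert‑butyl(dimethyl)silyl]oxy}‑12‑chloro‑11‑(2,2‑diethoxyethyl)‑7‑(dimethoxymethyl)‑2,6‑dimethyl‑10‑methylidenetetradeca‑2,13‑dien‑5‑yl acetate | CC(C)=CC[C@H](OC(C)=O)[C@@H](C)[C@H](C(OC)OC)C[C@H](O[Si](C)(C)C(C)(C)C)C(=C)[C@@H](CC(OCC)OCC)[C@H](Cl)C(Br)=C | intermediate
23 | (5S,6S,7R,9S,11R,12S)‑13‑bromo‑9‑{[tert‑butyl(dimethyl)silyl]oxy}‑12‑chloro‑7‑formyl‑2,6‑dimethyl‑10‑methylidene‑11‑(2‑oxoethyl)tetradeca‑2,13‑dien‑5‑yl acetate | CC(C)=CC[C@H](OC(C)=O)[C@@H](C)[C@H](C=O)C[C@H](O[Si](C)(C)C(C)(C)C)C(=C)[C@@H](CC=O)[C@H](Cl)C(Br)=C | intermediate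
24 | (2S,3S)‑2‑[(1R,2S,3S,4S,6S)‑3‑(1‑bromoethenyl)‑6‑{[tert‑butyl(dimethyl)silyl]oxy}‑2‑hydroxy‑5‑methylidene‑4‑(2‑oxoethyl)cycloheptyl]‑6‑methylhept‑5‑en‑3‑yl acetate | C=C(Br)[C@@H]1[C@@H](O)[C@@H]([C@H](C)[C@H](CC=C(C)C)OC(C)=O)C[C@H](O[Si](C)(C)C(C)(C)C)C(=C)[C@H]1CC=O | intermediate
25 | (2S,3S)‑2‑[(2R,3aR,4S,5R,7S,8aS)‑7‑{[tert‑butyl(dimethyl)silyl]oxy}‑2,4‑dihydroxy‑3,8‑dimethylidenedecahydroazulen‑5‑yl]‑6‑methylhept‑5‑en‑3‑yl acetate | C=C1[C@@H]2[C@@H](O)[C@@H]([C@H](C)[C@H](CC=C(C)C)OC(C)=O)C[C@H](O[Si](C)(C)C(C)(C)C)C(=C)[C@H]2C[C@H]1O | intermediate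
26 | (2S,3S)‑2‑[(2R,3aR,4S,5R,7S,8aS)‑2,4,7‑trihydroxy‑3,8‑dimethylidenedecahydroazulen‑5‑yl]‑6‑methylhept‑5‑en‑3‑yl acetate | C=C1[C@@H]2[C@@H](O)[C@@H]([C@H](C)[C@H](CC=C(C)C)OC(C)=O)C[C@H](O)C(=C)[C@H]2C[C@H]1O | target

**Totals**
Total step count: 17. Longest linear sequence: 12 (steps 1–5, then 11–17; the branch through steps 6–10 is equally long).

**Three steps most likely to fail**

Step 16. The seven‑membered closure may be slow or poorly selective at C3a/C4, the 2‑bromoallylchromium species may lose bromide to give an allene, and oligomers can form. The fallback sets out from 23 and changes the metal for the first closure. Indium powder with NaI in DMF/H2O performs the intramolecular Barbier allylation under conditions that tolerate both aldehydes and gives cycloheptanol 24, which can be sampled to check the C3a/C4 configuration. CrCl2/NiCl2 in DMF is then added to the same flask to close the five‑membered ring, and the path comes back to the route at 25. It needs no compound outside the list (F0).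

Step 11. The alkenylmagnesium 18 carries a γ‑chloride (cyclopropane formation or SN2′ loss is possible) and a basic centre next to an acidic lactone. The fallback sets out from 16 and keeps the carbinol as a silyl ether through the coupling. TESCl/imidazole gives the triethylsilyl ether F1. Exchange with i‑PrMgCl·LiCl and addition to 9 gives the silyloxy hydroxy enone F2. Ac2O/DMAP gives the acetate F3. HF·pyridine at 0 °C frees the allylic alcohol F4. PPh3/hexachloroacetone then chlorinates with inversion, and the path comes back to the route at 20.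

Step 9. The 2‑iodoallylchromium species may eliminate iodide, and the ligand has not been shown to control a γ‑substituted reagent with an enal; since the carbinol centre is later erased, both enantiopurity and anti selectivity are needed. The fallback sets out from 14 and 15 and replaces asymmetric catalysis by resolution. Indium‑mediated Barbier allylation in THF/H2O gives the anti adduct as a racemate, that is 16 together with its enantiomer F5. Esterification with (S)‑O‑methylmandelic acid (DCC, DMAP) gives the mandelate F6 from 16 and the diastereomeric mandelate F7 from F5, which are separated by chromatography. K2CO3/MeOH on F6 then comes back to the route at 16.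

**Further compounds**
F0 | step 16 | none | none
F1 | step 11 | {[(3R,4S)‑2‑bromo‑4‑(2,2‑diethoxyethyl)‑5‑iodohexa‑1,5‑dien‑3‑yl]oxy}(triethyl)silane | C=C(Br)[C@H](O[Si](CC)(CC)CC)[C@H](CC(OCC)OCC)C(I)=C
F2 | step 11 | (3R,4R,8R,9S,10S)‑2‑bromo‑4‑(2,2‑diethoxyethyl)‑8‑(dimethoxymethyl)‑10‑hydroxy‑9,13‑dimethyl‑5‑methylidene‑3‑[(triethylsilyl)oxy]tetradeca‑1,12‑dien‑6‑one | CC(C)=CC[C@H](O)[C@@H](C)[C@H](C(OC)OC)CC(=O)C(=C)[C@@H](CC(OCC)OCC)[C@@H](O[Si](CC)(CC)CC)C(Br)=C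
F3 | step 11 | (5S,6S,7R,11R,12R)‑13‑bromo‑11‑(2,2‑diethoxyethyl)‑7‑(dimethoxymethyl)‑2,6‑dimethyl‑10‑methylidene‑9‑oxo‑12‑[(triethylsilyl)oxy]tetradeca‑2,13‑dien‑5‑yl acetate | CC(C)=CC[C@H](OC(C)=O)[C@@H](C)[C@H](C(OC)OC)CC(=O)C(=C)[C@@H](CC(OCC)OCC)[C@@H](O[Si](CC)(CC)CC)C(Br)=C
F4 | step 11 | (5S,6S,7R,11R,12R)‑13‑bromo‑11‑(2,2‑diethoxyethyl)‑7‑(dimethoxymethyl)‑12‑hydroxy‑2,6‑dimethyl‑10‑methylidene‑9‑oxotetradeca‑2,13‑dien‑5‑yl acetate | CC(C)=CC[C@H](OC(C)=O)[C@@H](C)[C@H](C(OC)OC)CC(=O)C(=C)[C@@H](CC(OCC)OCC)[C@@H](O)C(Br)=C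
F5 | step 9 | (3S,4R)‑2‑bromo‑4‑(2,2‑diethoxyethyl)‑5‑iodohexa‑1,5‑dien‑3‑ol | C=C(Br)[C@@H](O)[C@@H](CC(OCC)OCC)C(I)=C
F6 | step 9 | (3R,4S)‑2‑bromo‑4‑(2,2‑diethoxyethyl)‑5‑iodohexa‑1,5‑dien‑3‑yl (2S)‑2‑methoxy‑2‑phenylacetate | C=C(Br)[C@H](OC(=O)[C@@H](OC)c1ccccc1)[C@H](CC(OCC)OCC)C(I)=C
F7 | step 9 | (3S,4R)‑2‑bromo‑4‑(2,2‑diethoxyethyl)‑5‑iodohexa‑1,5‑dien‑3‑yl (2S)‑2‑methoxy‑2‑phenylacetate | C=C(Br)[C@@H](OC(=O)[C@@H](OC)c1ccccc1)[C@@H](CC(OCC)OCC)C(I)=C
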